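Early in the amber run, over the first 1.8 h, L turned to J over the catalyst Z at 0.0635 h⁻¹ as a fraction of the charge, and I started my ladder of time scales there.

| flask | L | Z | J | time |
|---|---|---|---|---|
| amber | 300 mM | 0.600 mM |  |  |
| violet | 150 mM | 0.600 mM |  |  |
| green | 300 mM | 0.600 mM | 90.0 mM |  |
| ochre | 300 mM | 0.240 mM |  | 20 h |

| amber run: time / h | amber run: [J] / mM | violet run: time / h | violet run: [J] / mM | green run: time / h | green run: [J] / mM |
|---|---|---|---|---|---|
| 0.80 | 13.8 | 0.80 | 12.5 | 0.80 | 106.5 |
| 1.8 | 34.3 | 1.8 | 20.3 | 1.8 | 120.1 |
| 4.0 | 62.9 | 4.0 | 44.9 | 4.0 | 148.1 |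
| 8.9 | 103.9 | 8.9 | 74.8 | 8.9 | 182.1 |
| 20 | 132.9 | 20 | 98.6 | 20 | 202.4 |

(scatter of a reading: 2 mM)

- Overall: L -> J, with Z as catalyst.
- Constant volume, constant temperature.
- Bound and free are read together.
- An order is taken over about fifteen percent of the charge, up and down.

- how the opening rate goes with [L] round the charge of the amber run: the exponent of the rate at two percent of L gone to J (one fixed amount of J, the same in the runs compared)
- J in the ochre run at 20 h, as a share of the L charged

1. The first rung is one turnover. At that opening pace, each Z in amber made one J in 1.89 min.

2. The next rung is the fall of the rate. Between 8.9 h and 20 h, amber ran at 0.00871 h⁻¹ of the charge, which gave a fall time of 6.82 h, far longer than a turnover.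

3. Was this L running down, or J holding back? Over the first 4.0 h, violet, with half the L, made 0.714 of amber's J, and green, charged with J, made 0.924 of it. Amber's rate fell by a factor of 7.29, much more than the factor of 1.40 between amber's J and violet's, so I read the fall as working Z being lost.

4. The last rung is L. Amber's charge divided by the opening pace gives 15.7 h, longer than the fall time.

5. So I carried one number, J made per Z charged by 20 h: amber's reading gave 222, and I call this the count (turnover number). The share of the charge is the count times Z over L, so if ochre's Z keeps amber's count, ochre gives 17.7%.

6. The forecast was higher than my figure: 20% (17% to 24%), with an order of 0.4 (0.25 to 0.55). It held that “The loss must therefore be mainly catalyst dying with time”.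

The flask gave an order of 0.34 and 18.7% in ochre.

    Z + L ⇌ ZL, settled at all times (6.900 M⁻¹)
    ZL → J + Z (48.96 h⁻¹)
    Z + L → Ja + L (1.040 M⁻¹ h⁻¹)
    J → Yx (0.01321 h⁻¹)

Ochre's count was 234, a little above amber's. Ochre stopped short of more because of the passing of Z + L into Ja + L. The ochre run without that passing reached 41.4% of the charge at 20 h, a count of 517, about twice the real one.

(Readings and results were generated by integration for substances that don't exist, and the scatter is random.)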